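The 19-membered ring is opened at the diaryl ether bond between the oxygen of ring C (the hydroxylated ring) that sits meta to the ethano bridge and the ether carbon of ring D (the ring with no other substituent). That carbon is meta to the benzylic carbon and has no activating group, so it carries a chloride that stays silent through two B-alkyl Suzuki–Miyaura couplings and is then engaged in a palladium-catalysed C–O coupling. This one operation closes the macrocycle from a linear tetra-aryl chlorophenol. The neighbouring ring C oxygen, para to the bridge, is held as a benzyl ether: it leaves one nucleophile and, as an ortho substituent, speeds reductive elimination.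

Key step: step 5

Remark: ring A is the methoxy-bearing ring and ring B the para-linked ring. The target has no stereocentre, so no configuration has to be set. 4-(Benzyloxy)-3-hydroxybenzaldehyde is taken as commercially available.

Step 1
Reactants: 1 3-chlorostyrene (1-chloro-3-ethenylbenzene); 2 9-borabicyclo[3.3.1]nonane (9-BBN); 3 5-bromo-2-methoxyphenol
Product: 5 5-[2-(3-chlorophenyl)ethyl]-2-methoxyphenol, via alkylborane 4 (not isolated)
Conditions: 1, 9-BBN (1.1 equiv), THF, 0 °C to rt; then 3, Pd(dppf)Cl2 (5 mol %), 3 M aq NaOH, THF, 65 °C
Reagents that add atoms: none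
Why: 9-BBN hydroborates the styrene at the terminal carbon and the B-alkyl group is then transferred in a Suzuki–Miyaura coupling to the C–Br bond of 3, while Pd(dppf)Cl2 at 65 °C should leave the unactivated C–Cl bond untouched and the phenol is carried as its sodium salt.

Step 2
Reactants: 5 5-[2-(3-chlorophenyl)ethyl]-2-methoxyphenol; 6 4-bromophenylboronic acid
Product: 7 2-(4-bromophenoxy)-4-[2-(3-chlorophenyl)ethyl]-1-methoxybenzene
Conditions: Cu(OAc)2 (20 mol %), pyridine, 4 Å molecular sieves, CH2Cl2, O2 (1 atm), rt
Reagents that add atoms: none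
Why: Chan–Lam coupling, in which the boronic acid passes its aryl group to copper and C–O reductive elimination from trivalent copper gives the diaryl ether at room temperature, conditions under which neither the C–Br nor the C–Cl bond should react.

Step 3
Reactants: 8 4-(benzyloxy)-3-hydroxybenzaldehyde
Product: 9 2-(benzyloxy)-5-ethenylphenol
Conditions: Ph3PCH3Br (2.5 equiv), KOtBu (2.4 equiv), THF, 0 °C to rt
Reagents that add atoms: methyltriphenylphosphonium bromide, C[P+](c1ccccc1)(c1ccccc1)c1ccccc1.[Br-]
Why: Wittig methylenation; the phenoxide formed by the extra base is meta to the formyl group and not conjugated with it, so the aldehyde stays electrophilic.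

Step 4
Reactants: 9 2-(benzyloxy)-5-ethenylphenol; 2 9-borabicyclo[3.3.1]nonane (9-BBN); 7 2-(4-bromophenoxy)-4-[2-(3-chlorophenyl)ethyl]-1-methoxybenzene
Product: 11 2-(benzyloxy)-5-[2-(4-{5-[2-(3-chlorophenyl)ethyl]-2-methoxyphenoxy}phenyl)ethyl]phenol, via O-boryl alkylborane 10 (not isolated)
Conditions: 9, 9-BBN (2.2 equiv), THF, 0 °C to rt; then 7, Pd(dppf)Cl2 (5 mol %), 3 M aq NaOH, THF, 65 °C
Reagents that add atoms: none
Why: one equivalent of 9-BBN is consumed by the phenol with loss of H2, the second hydroborates the vinyl group at the terminal carbon, and the B-alkyl Suzuki–Miyaura coupling should then take place at the C–Br bond of 7 in preference to its C–Cl bond, the O–B bond being hydrolysed by the aqueous base.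

Step 5
Reactants: 11 2-(benzyloxy)-5-[2-(4-{5-[2-(3-chlorophenyl)ethyl]-2-methoxyphenoxy}phenyl)ethyl]phenol
Product: 12 ring C O-benzyl ether of the target (19-membered tetra-aryl macrocycle with OCH3 on ring A and OCH2Ph on ring C)
Conditions: Pd(OAc)2 (10 mol %), tBuXPhos (2-di-tert-butylphosphino-2',4',6'-triisopropylbiphenyl, 15 mol %), K3PO4 (3 equiv), degassed toluene, 100 °C, 11 added by syringe pump over 12 h (final 2 mM)
Reagents that add atoms: none
Why: Zerovalent palladium bearing the bulky biaryl phosphine inserts into the ring D C–Cl bond, the only carbon–halogen bond left; the potassium phenoxide of ring C then replaces chloride on divalent palladium and C–O reductive elimination forms the ether bond. The closest known reaction type is the Buchwald–Hartwig-type palladium-catalysed diaryl ether synthesis from unactivated aryl chlorides and ortho-substituted phenols, here run intramolecularly. The step closes one ring, the 19-membered macrocycle, end to end from the open tetra-aryl chain, the two CH2CH2 hinges letting the termini meet. No stereocentre is formed. The selectivity needed is ring closure over oligomerisation, which slow addition to a dilute catalyst solution should secure, and O-arylation only at the ring C oxygen meta to the bridge, which the benzyl ether on the neighbouring oxygen secures while also providing the ortho substituent that favours reductive elimination.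

Step 6
Reactants: 12 ring C O-benzyl ether of the target
Product: 13 CNP0132125.0 (target)
Conditions: H2 (1 atm), 10% Pd/C, EtOAc–MeOH, rt
Reagents that add atoms: none
Why: hydrogenolysis of the benzylic C–O bond over palladium frees the ring C phenol; the diaryl ethers, the methyl ether and the saturated bridges are inert and no halogen remains.

Compound list
1 | 3-chlorostyrene (1-chloro-3-ethenylbenzene) | C=Cc1cccc(Cl)c1 | starting material
2 | 9-borabicyclo[3.3.1]nonane (9-BBN) | [BH]1C2CCCC1CCC2 | starting material
3 | 5-bromo-2-methoxyphenol | COc1ccc(Br)cc1O | starting material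
4 | 9-[2-(3-chlorophenyl)ethyl]-9-borabicyclo[3.3.1]nonane | Clc1cccc(CCB2C3CCCC2CCC3)c1 | intermediate
5 | 5-[2-(3-chlorophenyl)ethyl]-2-methoxyphenol | COc1ccc(CCc2cccc(Cl)c2)cc1O | intermediate
6 | 4-bromophenylboronic acid | OB(O)c1ccc(Br)cc1 | starting material
7 | 2-(4-bromophenoxy)-4-[2-(3-chlorophenyl)ethyl]-1-methoxybenzene | COc1ccc(CCc2cccc(Cl)c2)cc1Oc1ccc(Br)cc1 | intermediate
8 | 4-(benzyloxy)-3-hydroxybenzaldehyde | O=Cc1ccc(OCc2ccccc2)c(O)c1 | starting material
9 | 2-(benzyloxy)-5-ethenylphenol | C=Cc1ccc(OCc2ccccc2)c(O)c1 | intermediate
10 | 9-{2-[4-(benzyloxy)-3-(9-borabicyclo[3.3.1]nonan-9-yloxy)phenyl]ethyl}-9-borabicyclo[3.3.1]nonane | C(Cc1ccc(OCc2ccccc2)c(OB2C3CCCC2CCC3)c1)B1C2CCCC1CCC2 | intermediate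
11 | 2-(benzyloxy)-5-[2-(4-{5-[2-(3-chlorophenyl)ethyl]-2-methoxyphenoxy}phenyl)ethyl]phenol | COc1ccc(CCc2cccc(Cl)c2)cc1Oc1ccc(CCc2ccc(OCc3ccccc3)c(O)c2)cc1 | intermediate
12 | ring C O-benzyl ether of the target macrocycle | COc1ccc2cc1Oc1ccc(cc1)CCc1ccc(OCc3ccccc3)c(c1)Oc1cccc(c1)CC2 | intermediate
13 | CNP0132125.0 | COc1ccc2cc1Oc1ccc(cc1)CCc1ccc(O)c(c1)Oc1cccc(c1)CC2 | target

Total step count: 6. Longest linear sequence: 5 steps (steps 1, 2, 4, 5 and 6, from 3-chlorostyrene).

Steps most likely to fail

Step 5. Intermolecular coupling to oligomers may outrun ring closure at the dilution that catalytic turnover still tolerates. Slow C–O reductive elimination from the electron-neutral aryl palladium phenoxide may also divert the chloride to hydrodechlorination. The fallback reverses the polarity at ring D and closes the ring by oxidative coupling at room temperature. It sets out from 11: Miyaura borylation of the C–Cl bond (Pd2(dba)3, XPhos, B2pin2, KOAc, dioxane, 100 °C) should give 2-(benzyloxy)-5-{2-[4-(2-methoxy-5-{2-[3-(4,4,5,5-tetramethyl-1,3,2-dioxaborolan-2-yl)phenyl]ethyl}phenoxy)phenyl]ethyl}phenol F1. An intramolecular Chan–Lam coupling of this boronate (Cu(OAc)2, pyridine, B(OH)3, 4 Å molecular sieves, MeCN, O2, rt to 40 °C, high dilution) comes back to the route at 12.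

Step 2. Protodeboronation and oxidative hydroxylation of the boronic acid may consume it faster than the ortho-substituted, electron-rich phenol is arylated, and turnover of catalytic copper may stall. The fallback uses an aryl halide as the electrophile in an Ullmann-type coupling. It sets out from 5: heating with excess 1,4-diiodobenzene (CuI, picolinic acid, K3PO4, DMSO, 90 °C, conditions that leave the C–Cl bond alone) should give 4-[2-(3-chlorophenyl)ethyl]-2-(4-iodophenoxy)-1-methoxybenzene F2. This iodide takes the place of 7 in the coupling of step 4 and comes back to the route at 11.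

Step 4. Hydroboration may stay incomplete because the phenol consumes borane, the electron-rich styrene may polymerise before it is hydroborated, and transmetalation of the hindered ate complex may be slow. The fallback joins the same two partners by a Heck reaction and saturates the alkene afterwards. It sets out from 9 and 7: Pd(OAc)2, P(o-tol)3, K2CO3, DMF, 100 °C should give 2-(benzyloxy)-5-[(E)-2-(4-{5-[2-(3-chlorophenyl)ethyl]-2-methoxyphenoxy}phenyl)ethenyl]phenol F3. Diimide reduction (TsNHNH2, NaOAc, THF–H2O, reflux), which spares the C–Cl bond and the benzyl ether, comes back to the route at 11.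

Further compounds
F1 | step 5 | 2-(benzyloxy)-5-{2-[4-(2-methoxy-5-{2-[3-(4,4,5,5-tetramethyl-1,3,2-dioxaborolan-2-yl)phenyl]ethyl}phenoxy)phenyl]ethyl}phenol | COc1ccc(CCc2cccc(B3OC(C)(C)C(C)(C)O3)c2)cc1Oc1ccc(CCc2ccc(OCc3ccccc3)c(O)c2)cc1
F2 | step 2 | 4-[2-(3-chlorophenyl)ethyl]-2-(4-iodophenoxy)-1-methoxybenzene | COc1ccc(CCc2cccc(Cl)c2)cc1Oc1ccc(I)cc1
F3 | step 4 | 2-(benzyloxy)-5-[(E)-2-(4-{5-[2-(3-chlorophenyl)ethyl]-2-methoxyphenoxy}phenyl)ethenyl]phenol | COc1ccc(CCc2cccc(Cl)c2)cc1Oc1ccc(/C=C/c2ccc(OCc3ccccc3)c(O)c2)cc1
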